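## The problem

Target 15 is 1-(5,7-dihydroxy-2,2-dimethylchroman-6-yl)-3-(2,2-dimethylchroman-6-yl)propan-1-one, an achiral dihydrochalcone. Ring A, the benzene ring that carries the ketone, is fused to dihydropyran ring C and is joined through a C(=O)–CH2–CH2 chain to a second chroman made of benzene ring B and dihydropyran ring D. There is no stereocentre, so the whole difficulty is regiochemical. Ring A is a fully differentiated phloroglucinol: the ketone carbon sits on C6 between two free hydroxyls, the oxygen para to it is the ring oxygen of ring C, and the CH2 of ring C sits on the carbon between that oxygen and one hydroxyl. Direct acylation of a ring A/C chromandiol, or closure of ring C on an acylphloroglucinol, can each also deliver the isomer with the ring oxygen ortho to the ketone. Ring B is the easier half, since it only needs the chain para to the ring D oxygen and ring D ortho to it. The sensitive points are the electron-rich ring A, which is oxidised by air once deprotonated, the tertiary aryl ethers of rings C and D, which can ionise in hot strong acid, and the aryl ketone, which should not be present during a forcing reduction. The feature that opens the route is the unit C6(ring A)–C(=O)–CH2 with a hydroxyl on the neighbouring C5: it maps onto C4a–C4–C3 and O1 of a 3-substituted 4-hydroxycoumarin, whose only extra atom, C2, can leave as CO2. The ring A part of such a coumarin comes from threefold-symmetric phloroglucinol, so the acyl carbon can be placed before any difference between the three oxygens exists.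

## Retrosynthesis

**15 back to 13.** No bond of the target is cut here; a carbon is added. The α-carbon of the ketone receives a carboxyl group (keto acid 14), which is closed as a lactone onto the C5 oxygen to give pyranocoumarin 13. The neighbouring cut, the aryl–carbonyl bond alone, would lead to a Friedel–Crafts acylation that cannot tell C6 from C8 of a chromandiol. The lactone route forms that bond on a symmetric ring instead. The forward step must open the lactone with hydroxide and lose CO2 without harming the ethers.

**13 back to 10 and 11.** The O7–C(CH3)2 and C8–CH2 bonds of ring C are cut, giving trihydroxycoumarin 10 and 2-methylbut-3-en-2-ol 11. Ring C is made at this stage because O1 is locked in the lactone and the 5-hydroxyl is hydrogen-bonded to the C4 oxygen, so the 7-oxygen is the only free phenol. Closing ring C after lactone opening would let two ortho hydroxyls compete with the para one. Closing it before the coumarin is made would desymmetrise the phenol and move the regiochemical problem into the key step. The forward reaction needs one prenyl unit only, on ring A, and closure on O7. Alkylation at C6 with closure on that same oxygen is equally acceptable, because the later lactone opening makes the two carbons flanking the 7-oxygen equivalent and so leads to the same ketone 15.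

**10 back to 8 and 9.** The C4–C4a and O1–C2 bonds are cut. This splits the molecule into phloroglucinol 9 and malonic acid 8, which already carries the α-carbon, the β-carbon and rings B and D. It is the largest simplification in the route and raises no regiochemical question. The forward reaction must stop after one annulation.

**8 back to 4 and 5.** Diacid 8 comes from diester 7 by saponification and 7 from alkylidene malonate 6 by hydrogenation. Cutting the C=C bond of 6 gives chromene aldehyde 4 and diethyl malonate 5. A Knoevenagel condensation is preferred to alkylating 5 with a benzylic halide, which would need extra steps from the aldehyde and risks dialkylation. The hydrogenation also saturates C3=C4 of the chromene, so ring D reaches the chroman level at no extra cost.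

**4 back to 1 and 2.** The C4–C4a bond of ring D is cut by an aryl propargyl ether Claisen transform (ether 3), and the ether O–C bond leads to 4-hydroxybenzaldehyde 1 and 3-chloro-3-methylbut-1-yne 2. Acid-mediated alkylation of the deactivated ring of 1 is the shorter neighbour but is unreliable. The Claisen route is intramolecular, the two ortho positions of 1 are equivalent, and the formyl group is in place from the start.

## Roads not taken

**Alternative 1:** Ring B is cut at C4a–C8a and C5–C6 and traced to a pyridazine. On heating, alkynyl pyridazine A2 would undergo an intramolecular inverse-demand Diels–Alder reaction through its ether tether, lose N2 and give A1, the bis(methoxymethyl) ether of the target; acid would then remove the acetals.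
- Merits: rings B and D form together without any Friedel–Crafts chemistry, and the position of the chain on ring B is fixed by the substitution of the pyridazine.
- Weak points: an unactivated terminal alkyne and a pyridazine carrying an alkoxy donor are poorly matched, so high temperatures are expected, at which a tertiary alkyl heteroaryl ether can eliminate. Making A2 needs substitution by a hindered tertiary alkoxide and two protecting-group operations.
- Comparison: for rings B and D the regiocontrol is as good as in the chosen plan, but no better, since the Claisen step on a para-substituted ether is equally unambiguous. A2 must already contain the complete, correctly substituted ring A/C ketone, which is the real problem and is left unsolved. The chosen plan makes rings B and D in two steps and spends its key step on ring A.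

**Alternative 2:** Ring D is cut at C4–C4a. Acid would rearrange spirodienone A4 by a dienone–phenol shift of the ring CH2 from the spiro carbon to the neighbouring carbon, expanding the tetrahydrofuran and aromatising to chromanol A3 (2,2-dimethylchroman-6-ol).
- Merits: the conditions are mild and the ring D regiochemistry is clean. In mildness it is better than the Claisen step at about 190 °C.
- Weak points: A3 carries a hydroxyl at C6 where the target has carbon. The oxygen would have to be activated and replaced by the three-carbon chain through a cross-coupling, so an oxidation and a deoxygenative C–C coupling are spent on a centre that 4-hydroxybenzaldehyde 1 supplies as carbon from the start. Migration of oxygen instead of carbon is a further possible leak.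
- Comparison: the chosen plan sets against the milder ring closure a shorter, redox-neutral path to the same half, and again a solution for ring A that this alternative does not offer.

**Alternative 3:** Ring D is cut at O1–C2 and C3–C4. Heating hydroxybenzyl alcohol A6 would dehydrate it to an ortho-quinone methide, which adds isobutylene A7 in a hetero-Diels–Alder reaction to give ester A5, methyl 3-(2,2-dimethylchroman-6-yl)propanoate.
- Merits: the polarisation of the two partners fixes the gem-dimethyl carbon on oxygen, and A5 already holds the whole three-carbon chain at the right oxidation level. On paper this is the shortest road: hydrolysis and one acylation of a ring A/C partner would finish the skeleton in fewer steps than the chosen plan.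
- Weak points: A7 is a gaseous, weakly nucleophilic alkene that needs pressure, excess and heat, and the quinone methide can oligomerise. The final union is a Friedel–Crafts acylation that must choose between the carbon flanked by two hydroxyls and the carbon next to the ring oxygen, with no element of control.
- Comparison: the chosen plan is longer. It sets against this a placement of the acyl group that symmetry guarantees, and a ring C closure that is steered by the lactone and indifferent to the site of C-alkylation.

Key step: step 6

Remark on the chemistry: compounds 10, 12 and 13 are written as 4-hydroxy-2-pyranone tautomers; they may equally react as 2-hydroxy-4-pyranones.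

## Route

Step 1
Reactants: 1 4-hydroxybenzaldehyde; 2 3-chloro-3-methylbut-1-yne
Product: 3 4-[(2-methylbut-3-yn-2-yl)oxy]benzaldehyde
Conditions: K2CO3, KI (cat.), CuI (cat.), acetone, reflux
Reagents that add atoms: none
Why: Copper-assisted etherification of a phenoxide with a tertiary propargylic chloride, a standard entry to 1,1-dimethylpropargyl aryl ethers; the acidic para-formyl phenol is fully deprotonated by K2CO3 and CuI activates the propargylic chloride so that substitution outruns elimination.

Step 2
Reactants: 3 4-[(2-methylbut-3-yn-2-yl)oxy]benzaldehyde
Product: 4 2,2-dimethyl-2H-chromene-6-carbaldehyde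
Conditions: N,N-diethylaniline, 190 °C
Reagents that add atoms: none
Why: Aryl propargyl ether Claisen rearrangement: [3,3] shift to the ortho carbon, enolisation, 1,5-hydrogen shift and oxa-6π electrocyclisation close ring D as the chromene. The two ortho positions are equivalent, so only one product can form.

Step 3
Reactants: 4 2,2-dimethyl-2H-chromene-6-carbaldehyde; 5 diethyl malonate
Product: 6 diethyl 2-[(2,2-dimethyl-2H-chromen-6-yl)methylidene]propanedioate
Conditions: piperidine (cat.), AcOH (cat.), toluene, reflux, Dean–Stark
Reagents that add atoms: none
Why: Knoevenagel condensation of a non-enolisable aryl aldehyde with a malonate, driven by azeotropic removal of water; the chromene double bond is inert to the amine catalyst.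

Step 4
Reactants: 6 diethyl 2-[(2,2-dimethyl-2H-chromen-6-yl)methylidene]propanedioate
Product: 7 diethyl 2-[(2,2-dimethyl-3,4-dihydro-2H-chromen-6-yl)methyl]propanedioate
Conditions: H2 (1 atm), 10% Pd/C, EtOAc, rt
Reagents that add atoms: none
Why: Heterogeneous catalytic hydrogenation should saturate both the benzylidene malonate C=C and the styrene-type C3=C4 of the chromene in one operation. The esters and the aryl ether are inert and no stereocentre arises.

Step 5
Reactants: 7 diethyl 2-[(2,2-dimethyl-3,4-dihydro-2H-chromen-6-yl)methyl]propanedioate
Product: 8 2-[(2,2-dimethyl-3,4-dihydro-2H-chromen-6-yl)methyl]propanedioic acid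
Conditions: KOH, EtOH–H2O, reflux; then HCl (aq.), 0 °C
Reagents that add atoms: potassium hydroxide, [K+].[OH-]
Why: Saponification of a malonic diester by acyl–oxygen cleavage; cold acidification and drying below 50 °C keep the substituted malonic acid from decarboxylating.

Step 6
Reactants: 8 2-[(2,2-dimethyl-3,4-dihydro-2H-chromen-6-yl)methyl]propanedioic acid; 9 phloroglucinol (benzene-1,3,5-triol, anhydrous, 1.5 equiv)
Product: 10 3-[(2,2-dimethyl-3,4-dihydro-2H-chromen-6-yl)methyl]-4,5,7-trihydroxy-2H-chromen-2-one
Conditions: POCl3 (3 equiv), fused ZnCl2 (3 equiv), 65 °C; then ice–water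
Reagents that add atoms: none
Why: POCl3 turns the diacid into an acyl dichlorophosphate or acyl chloride that esterifies one hydroxyl of 9, and ZnCl2 activates the second acyl group for intramolecular Friedel–Crafts attack by the neighbouring ring carbon; enolisation of the β-keto lactone then gives the 4-hydroxycoumarin. The closest known reaction type is the POCl3/ZnCl2 condensation of phenols with malonic and monosubstituted malonic acids to 4-hydroxycoumarins, which is established for phloroglucinol itself. The pyranone closes by 6-exo-trig acyl substitution at the activated carbonyl, and the same mode applies through oxygen if C-acylation happens to come first. No stereocentre is formed. Regiochemistry needs no control because all three ring carbons and all three hydroxyls of 9 are equivalent. Mono-annulation is needed and is secured by the excess of 9 and by the deactivation of ring A once it carries the acyl group. Chemoselectivity against ring B rests on the fact that the carbons next to its benzylic carbon are meta to the ether oxygen, so indanone formation should not compete with acylation of the far more nucleophilic 9. The acidic product should be separable by extraction into aqueous NaHCO3 and reprecipitation with acid.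

Step 7
Reactants: 10 3-[(2,2-dimethyl-3,4-dihydro-2H-chromen-6-yl)methyl]-4,5,7-trihydroxy-2H-chromen-2-one; 11 2-methylbut-3-en-2-ol (1.1 equiv, added slowly)
Product: 13 3-[(2,2-dimethyl-3,4-dihydro-2H-chromen-6-yl)methyl]-4,5-dihydroxy-8,8-dimethyl-9,10-dihydro-2H,8H-pyrano[2,3-f]chromen-2-one, via 8-prenyl coumarin 12 (not isolated)
Conditions: BF3·OEt2 (0.3 equiv), dioxane, 25 °C; then TsOH·H2O (0.2 equiv), 80 °C
Reagents that add atoms: none
Why: Acid-mediated Friedel–Crafts prenylation of the phloroglucinol-type ring A by the dimethylallyl cation gives 12, and Markovnikov hydroalkoxylation of the prenyl double bond by the neighbouring phenol then closes ring C, a chroman annulation known for hydroxycoumarins. A prenyl group at C8 can close only on O7 because O1 is held in the lactone, and the 5-hydroxyl is tied up in a hydrogen bond to the C4 oxygen. Any prenylation at C6 that closes on the same 7-oxygen is harmless, since step 8 makes the two carbons flanking that oxygen equivalent and converges on the same ketone; alkylation at the already substituted C3 should be reversible under acid.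

Step 8
Reactants: 13 3-[(2,2-dimethyl-3,4-dihydro-2H-chromen-6-yl)methyl]-4,5-dihydroxy-8,8-dimethyl-9,10-dihydro-2H,8H-pyrano[2,3-f]chromen-2-one
Product: 15 1-(5,7-dihydroxy-2,2-dimethyl-3,4-dihydro-2H-chromen-6-yl)-3-(2,2-dimethyl-3,4-dihydro-2H-chromen-6-yl)propan-1-one, via keto acid 14 (not isolated)
Conditions: NaOH (10% aq.), degassed, N2, reflux; then HCl (aq.), 0 to 50 °C
Reagents that add atoms: none
Why: Alkaline hydrolysis of the lactone of a 3-substituted 4-hydroxycoumarin, the known degradation of such coumarins to 2-hydroxyaryl ketones; acidification gives β-keto acid 14, which should lose CO2 through the usual cyclic transition state. The former lactone oxygen O1 becomes the second hydroxyl ortho to the ketone, the ring C oxygen ends para to it, and exclusion of air protects the phenolate of ring A.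

## Compound list

1 | 4-hydroxybenzaldehyde | O=Cc1ccc(O)cc1 | starting material
2 | 3-chloro-3-methylbut-1-yne | CC(C)(Cl)C#C | starting material
3 | 4-[(2-methylbut-3-yn-2-yl)oxy]benzaldehyde | O=Cc1ccc(OC(C)(C)C#C)cc1 | intermediate
4 | 2,2-dimethyl-2H-chromene-6-carbaldehyde | O=Cc1ccc2OC(C)(C)C=Cc2c1 | intermediate
5 | diethyl malonate | CCOC(=O)CC(=O)OCC | starting material
6 | diethyl 2-[(2,2-dimethyl-2H-chromen-6-yl)methylidene]propanedioate | CCOC(=O)C(=Cc1ccc2OC(C)(C)C=Cc2c1)C(=O)OCC | intermediate
7 | diethyl 2-[(2,2-dimethyl-3,4-dihydro-2H-chromen-6-yl)methyl]propanedioate | CCOC(=O)C(Cc1ccc2OC(C)(C)CCc2c1)C(=O)OCC | intermediate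
8 | 2-[(2,2-dimethyl-3,4-dihydro-2H-chromen-6-yl)methyl]propanedioic acid | OC(=O)C(Cc1ccc2OC(C)(C)CCc2c1)C(=O)O | intermediate
9 | phloroglucinol (benzene-1,3,5-triol) | Oc1cc(O)cc(O)c1 | starting material
10 | 3-[(2,2-dimethyl-3,4-dihydro-2H-chromen-6-yl)methyl]-4,5,7-trihydroxy-2H-chromen-2-one | O=C1Oc2cc(O)cc(O)c2C(O)=C1Cc1ccc2OC(C)(C)CCc2c1 | intermediate
11 | 2-methylbut-3-en-2-ol | CC(C)(O)C=C | starting material
12 | 3-[(2,2-dimethyl-3,4-dihydro-2H-chromen-6-yl)methyl]-4,5,7-trihydroxy-8-(3-methylbut-2-en-1-yl)-2H-chromen-2-one | O=C1Oc2c(CC=C(C)C)c(O)cc(O)c2C(O)=C1Cc1ccc2OC(C)(C)CCc2c1 | intermediate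
13 | 3-[(2,2-dimethyl-3,4-dihydro-2H-chromen-6-yl)methyl]-4,5-dihydroxy-8,8-dimethyl-9,10-dihydro-2H,8H-pyrano[2,3-f]chromen-2-one (ring C on coumarin C8 and O7) | O=C1Oc2c3CCC(C)(C)Oc3cc(O)c2C(O)=C1Cc1ccc2OC(C)(C)CCc2c1 | intermediate
14 | 3-(5,7-dihydroxy-2,2-dimethyl-3,4-dihydro-2H-chromen-6-yl)-2-[(2,2-dimethyl-3,4-dihydro-2H-chromen-6-yl)methyl]-3-oxopropanoic acid | OC(=O)C(Cc1ccc2OC(C)(C)CCc2c1)C(=O)c1c(O)cc2OC(C)(C)CCc2c1O | intermediate
15 | 1-(5,7-dihydroxy-2,2-dimethyl-3,4-dihydro-2H-chromen-6-yl)-3-(2,2-dimethyl-3,4-dihydro-2H-chromen-6-yl)propan-1-one | CC1(C)CCc2cc(CCC(=O)c3c(O)cc4c(c3O)CCC(C)(C)O4)ccc2O1 | target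

## Step count and least certain steps

Total step count: 8. Longest linear sequence: 8 steps, from 1 to 15.

**Step 6 (key step).** The most likely failure is over-reaction: a second malonyl unit may annulate onto the remaining hydroxyls of ring A, or the enolic hydroxyl may be chlorinated or phosphorylated by POCl3. Intramolecular acylation of ring B to an indanone may divert part of the activated acid, and the Lewis acid may ionise the tertiary ether of ring D. Fallback: from 8, esterification with 2,4,6-trichlorophenol and POCl3 should give bis(2,4,6-trichlorophenyl) 2-[(2,2-dimethyl-3,4-dihydro-2H-chromen-6-yl)methyl]propanedioate F1. This isolable active ester is then heated with 9 in diphenyl ether at about 200 °C without any Lewis acid. Thermal acylation through an acylketene forms the same two bonds and rejoins the route at 10.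

**Step 7.** Three processes may compete: alkylation at the enolic C3, closure of a C6-prenyl group onto the 5-oxygen instead of the 7-oxygen, and a second prenylation of ring A. All follow from the high nucleophilicity of the substrate towards a free cation. Only closure on the 5-oxygen would lead to the wrong ketone, because alkylation at C6 with closure on the 7-oxygen converges on 15 in step 8. Fallback: from 10, the lactone is opened first with hot aqueous NaOH and acid to give 3-(2,2-dimethyl-3,4-dihydro-2H-chromen-6-yl)-1-(2,4,6-trihydroxyphenyl)propan-1-one F2. Its non-chelated para hydroxyl is etherified with 2 (K2CO3, KI, CuI, acetone) to give 1-[2,6-dihydroxy-4-[(2-methylbut-3-yn-2-yl)oxy]phenyl]-3-(2,2-dimethyl-3,4-dihydro-2H-chromen-6-yl)propan-1-one F3. Thermal Claisen rearrangement, in which the ether oxygen necessarily becomes the ring oxygen and the two ortho carbons are equivalent, gives 1-(5,7-dihydroxy-2,2-dimethyl-2H-chromen-6-yl)-3-(2,2-dimethyl-3,4-dihydro-2H-chromen-6-yl)propan-1-one F4. Hydrogenation over Pd/C then rejoins the route at 15.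

**Step 8.** Hydroxide attack on the lactone carbonyl may be slow, because the substrate is present as a polyanion, and the electron-rich phenolate of ring A may be oxidised during prolonged heating. Fallback: from 8, thermal decarboxylation gives 3-(2,2-dimethyl-3,4-dihydro-2H-chromen-6-yl)propanoic acid F5. Separately, 9 and 11 under acid give 2,2-dimethyl-3,4-dihydro-2H-chromene-5,7-diol F6. Friedel–Crafts acylation of F6 with F5 in BF3·OEt2 at about 80 °C, followed by chromatographic removal of the product of acylation at C8, returns to the route at 15. This gives up the built-in regiocontrol and is a last resort.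

**Step 1.** Elimination of HCl from the tertiary chloride and slow substitution by the weakly nucleophilic para-formyl phenoxide may leave the conversion low. Fallback: from 1, C-prenylation with prenyl bromide in aqueous KOH gives 4-hydroxy-3-(3-methylbut-2-en-1-yl)benzaldehyde F7. Acid cyclisation on a sulfonic acid resin (Amberlyst 15) gives 2,2-dimethyl-3,4-dihydro-2H-chromene-6-carbaldehyde F8. Knoevenagel condensation with 5 gives diethyl 2-[(2,2-dimethyl-3,4-dihydro-2H-chromen-6-yl)methylidene]propanedioate F9, and hydrogenation over Pd/C rejoins the route at 7.

## Further compounds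

F1 | step 6 | bis(2,4,6-trichlorophenyl) 2-[(2,2-dimethyl-3,4-dihydro-2H-chromen-6-yl)methyl]propanedioate | O=C(Oc1c(Cl)cc(Cl)cc1Cl)C(Cc1ccc2OC(C)(C)CCc2c1)C(=O)Oc1c(Cl)cc(Cl)cc1Cl
F2 | step 7 | 3-(2,2-dimethyl-3,4-dihydro-2H-chromen-6-yl)-1-(2,4,6-trihydroxyphenyl)propan-1-one | O=C(CCc1ccc2OC(C)(C)CCc2c1)c1c(O)cc(O)cc1O
F3 | step 7 | 1-[2,6-dihydroxy-4-[(2-methylbut-3-yn-2-yl)oxy]phenyl]-3-(2,2-dimethyl-3,4-dihydro-2H-chromen-6-yl)propan-1-one | O=C(CCc1ccc2OC(C)(C)CCc2c1)c1c(O)cc(OC(C)(C)C#C)cc1O
F4 | step 7 | 1-(5,7-dihydroxy-2,2-dimethyl-2H-chromen-6-yl)-3-(2,2-dimethyl-3,4-dihydro-2H-chromen-6-yl)propan-1-one | O=C(CCc1ccc2OC(C)(C)CCc2c1)c1c(O)cc2OC(C)(C)C=Cc2c1O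
F5 | step 8 | 3-(2,2-dimethyl-3,4-dihydro-2H-chromen-6-yl)propanoic acid | OC(=O)CCc1ccc2OC(C)(C)CCc2c1
F6 | step 8 | 2,2-dimethyl-3,4-dihydro-2H-chromene-5,7-diol | CC1(C)CCc2c(O)cc(O)cc2O1
F7 | step 1 | 4-hydroxy-3-(3-methylbut-2-en-1-yl)benzaldehyde | O=Cc1ccc(O)c(CC=C(C)C)c1
F8 | step 1 | 2,2-dimethyl-3,4-dihydro-2H-chromene-6-carbaldehyde | O=Cc1ccc2OC(C)(C)CCc2c1
F9 | step 1 | diethyl 2-[(2,2-dimethyl-3,4-dihydro-2H-chromen-6-yl)methylidene]propanedioate | CCOC(=O)C(=Cc1ccc2OC(C)(C)CCc2c1)C(=O)OCC
A1 | alternative 1 | 1-[5,7-bis(methoxymethoxy)-2,2-dimethyl-3,4-dihydro-2H-chromen-6-yl]-3-(2,2-dimethyl-3,4-dihydro-2H-chromen-6-yl)propan-1-one | CC1(C)CCc2cc(CCC(=O)c3c(OCOC)cc4OC(C)(C)CCc4c3OCOC)ccc2O1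
A2 | alternative 1 | 1-[5,7-bis(methoxymethoxy)-2,2-dimethyl-3,4-dihydro-2H-chromen-6-yl]-3-[6-[(2-methylhex-5-yn-2-yl)oxy]pyridazin-3-yl]propan-1-one | C#CCCC(C)(C)Oc1ccc(CCC(=O)c2c(OCOC)cc3OC(C)(C)CCc3c2OCOC)nn1
A3 | alternative 2 | 2,2-dimethyl-3,4-dihydro-2H-chromen-6-ol | CC1(C)CCc2cc(O)ccc2O1
A4 | alternative 2 | 2,2-dimethyl-1-oxaspiro[4.5]deca-6,9-dien-8-one | CC1(C)CCC2(O1)C=CC(=O)C=C2
A5 | alternative 3 | methyl 3-(2,2-dimethyl-3,4-dihydro-2H-chromen-6-yl)propanoate | COC(=O)CCc1ccc2OC(C)(C)CCc2c1
A6 | alternative 3 | methyl 3-[4-hydroxy-3-(hydroxymethyl)phenyl]propanoate | COC(=O)CCc1ccc(O)c(CO)c1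
A7 | alternative 3 | isobutylene (2-methylprop-1-ene) | CC(C)=C
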